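**Retrosynthetic overview**

1. The last event is hydrogenolysis of a perbenzylated, C8-brominated dimer. Before that, the lower pyran ring is cut in one stroke at O1–C2 and C3–C4 into an o-quinone methide of the lower A-ring and a (Z)-2-arylvinyl tri-O-benzylgallate.
2. Enabling feature: in the lower (epicatechin) unit, C4 is an unsubstituted CH2 on C4a, ortho to the phenolic oxygen O1 on C8a of the phloroglucinol A-ring. This 2-hydroxybenzyl unit is an o-quinone methide retron, and the cis C2-aryl/C3-acyloxy pair maps onto a (Z)-enol ester whose para-oxygenated aryl ring fixes the regiochemistry.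
3. The quinone methide is carried as a 2-(tosylmethyl)phenol with C8 blocked by bromine. This lets the interflavan bond (upper C4 to lower C6) be made first, by Friedel–Crafts coupling with a C4-activated epiafzelechin 3-O-gallate.
4. Ring order: upper pyran ring from the chiral pool, then the C4–C6 interflavan bond, then the lower pyran ring last (key step). The enol ester comes from an aryl alkyne and the protected gallic acid.

Key step: step 10

Remark: (−)-epiafzelechin (1), a catalogue flavan-3-ol, is taken as the purchasable source of the upper unit, so only the lower unit is built de novo; flavan numbering is used, "upper" meaning the epiafzelechin unit and "lower" the epicatechin unit.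

**Route**

Step 1
Reactants: 1 (−)-epiafzelechin
Product: 2 (2R,3R)-5,7-bis(benzyloxy)-2-[4-(benzyloxy)phenyl]chroman-3-ol (5,7,4′-tri-O-benzyl-(−)-epiafzelechin)
Conditions: BnBr (3.2 equiv), K2CO3, DMF, 0 °C to rt
Reagents that add atoms: benzyl bromide, BrCc1ccccc1
Why: Williamson etherification, in which K2CO3 ionises only the three phenols and not the secondary C3 alcohol, so C2 and C3 are untouched.

Step 2
Reactants: 2 5,7,4′-tri-O-benzyl-(−)-epiafzelechin
Product: 3 (2R,3R,4S)-5,7-bis(benzyloxy)-2-[4-(benzyloxy)phenyl]-4-(2-ethoxyethoxy)chroman-3-ol (the 4β ether)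
Conditions: DDQ (2 equiv), 2-ethoxyethanol, CH2Cl2, rt
Reagents that add atoms: 2-ethoxyethanol, OCCOCC
Why: DDQ benzylic oxidation, in which hydride abstraction at C4 (activated by the 5,7-dioxygenated A-ring) gives a cation that the alcohol should trap anti to the 3-hydroxyl as the 4β ether, a configuration that is erased again on ionisation in step 7.

Step 3
Reactants: 3 4β-(2-ethoxyethoxy) alcohol; 4 3,4,5-tris(benzyloxy)benzoic acid
Product: 5 (2R,3R,4S)-5,7-bis(benzyloxy)-2-[4-(benzyloxy)phenyl]-4-(2-ethoxyethoxy)chroman-3-yl 3,4,5-tris(benzyloxy)benzoate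
Conditions: DCC, DMAP, CH2Cl2, rt to 40 °C
Reagents that add atoms: none
Why: Steglich esterification, which acylates the hindered axial 3-hydroxyl under neutral conditions that leave the acid-labile C4 ether in place and create no stereocentre.

Step 4
Reactants: 6 2,4,6-trihydroxybenzaldehyde
Product: 7 4,6-bis(benzyloxy)-2-hydroxybenzaldehyde
Conditions: BnBr (2.05 equiv), K2CO3, DMF, rt
Reagents that add atoms: benzyl bromide, BrCc1ccccc1
Why: Williamson etherification, in which the para-hydroxyl and one of the two equivalent ortho-hydroxyls are benzylated while the last ortho-hydroxyl is held back by its hydrogen bond to the aldehyde.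

Step 5
Reactants: 7 4,6-bis(benzyloxy)-2-hydroxybenzaldehyde
Product: 8 4,6-bis(benzyloxy)-3-bromo-2-hydroxybenzaldehyde
Conditions: NBS (1.0 equiv), iPr2NH (cat.), CH2Cl2, 0 °C
Reagents that add atoms: N-bromosuccinimide, BrN1C(=O)CCC1=O
Why: Electrophilic aromatic bromination, in which amine-mediated delivery of bromine ortho to the free phenol (C3) should be preferred over C5, which is flanked by two benzyloxy groups.

Step 6
Reactants: 8 4,6-bis(benzyloxy)-3-bromo-2-hydroxybenzaldehyde
Product: 10 3,5-bis(benzyloxy)-2-bromo-6-[(4-methylbenzenesulfonyl)methyl]phenol, via salicyl alcohol 9 (not isolated)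
Conditions: NaBH4, THF/MeOH, 0 °C; then TolSO2Na (3 equiv), HCO2H/H2O, 0 °C to rt
Reagents that add atoms: sodium 4-methylbenzenesulfinate, [Na+].[O-]S(=O)c1ccc(C)cc1
Why: Carbonyl reduction followed by sulfinate capture, in which the salicyl alcohol ionises in formic acid to a benzylic cation/o-quinone methide that the soft sulfinate sulfur should trap far faster than any arene, the usual entry to 2-(sulfonylmethyl)phenols.

Step 7
Reactants: 5 C4-activated epiafzelechin gallate; 10 bromo sulfonylmethyl phenol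
Product: 11 5,7,4′-tri-O-benzyl-4β-{2,6-bis(benzyloxy)-3-bromo-4-hydroxy-5-[(4-methylbenzenesulfonyl)methyl]phenyl}-(−)-epiafzelechin 3-O-[3,4,5-tris(benzyloxy)benzoate]
Conditions: 10 (1.5 equiv), TMSOTf (0.5 equiv), CH2Cl2, −78 to −40 °C; then pH 7 buffer
Reagents that add atoms: none
Why: Friedel–Crafts-type interflavan coupling, in which TMSOTf ionises the C4 ether of 5, the 3-O-galloyl group shields the α face by acyloxonium participation, and the only free ring carbon of 10 (para to the phenol, the ortho positions carrying bromine and the sulfonylmethyl group) attacks from the β face to set the 3,4-trans (4β) configuration at the upper C4.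

Step 8
Reactants: 12 3,4-bis(benzyloxy)benzaldehyde
Product: 13 1,2-bis(benzyloxy)-4-ethynylbenzene
Conditions: dimethyl (1-diazo-2-oxopropyl)phosphonate, K2CO3, MeOH, rt
Reagents that add atoms: dimethyl (1-diazo-2-oxopropyl)phosphonate, COP(=O)(OC)C(=[N+]=[N-])C(C)=O
Why: Ohira–Bestmann (Seyferth–Gilbert) homologation, which converts the aryl aldehyde into the terminal alkyne under K2CO3/MeOH, conditions to which benzyl ethers are inert.

Step 9
Reactants: 13 1,2-bis(benzyloxy)-4-ethynylbenzene; 4 3,4,5-tris(benzyloxy)benzoic acid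
Product: 14 (Z)-2-[3,4-bis(benzyloxy)phenyl]ethenyl 3,4,5-tris(benzyloxy)benzoate
Conditions: [Ru(η3-CH2C(CH3)CH2)2(Ph2P(CH2)4PPh2)] (2 mol %), toluene, 60 °C
Reagents that add atoms: none
Why: Ruthenium-catalysed anti-Markovnikov addition of a carboxylic acid to a terminal alkyne through a ruthenium vinylidene, for which this bis(allyl)diphosphine catalyst is known to deliver the (Z)-enol ester.

Step 10
Reactants: 11 upper unit carrying the latent quinone methide; 14 (Z)-enol gallate
Product: 16 5,7,4′-tri-O-benzyl-(−)-epiafzelechin 3-O-(tri-O-benzylgallate)-(4β→6)-8-bromo-5,7,3′,4′-tetra-O-benzyl-(−)-epicatechin 3-O-(tri-O-benzylgallate), via o-quinone methide 15 (not isolated)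
Conditions: 14 (2.5 equiv), K2CO3 (1.5 equiv, powdered), quinidine- or quinine-derived 3,5-bis(trifluoromethyl)phenyl squaramide (10 mol %, one pseudoenantiomer, chosen for the configuration of 16), toluene/CH2Cl2, 0 °C to rt
Reagents that add atoms: none
Why: Proposed new method: K2CO3 deprotonates the phenol of 11 and 1,4-elimination of toluenesulfinate unveils o-quinone methide 15 (heterodiene O=C8a–C4a=CH2 of the lower A-ring), which is held by the two squaramide N–H bonds while the (Z)-enol ester 14 adds in an inverse-electron-demand oxa-Diels–Alder reaction; the closest known reaction types are the [4+2] cycloaddition of o-quinone methides with electron-rich styrenes to give flavans and squaramide-controlled additions to o-quinone methides released from 2-(sulfonylmethyl)phenols, whereas catalyst-controlled facial selection of a simple enol-ester dienophile has no precedent. The lower pyran ring is closed in a single concerted but asynchronous [4+2] event in which C3–C4 bonding runs ahead and O1–C2 closes the six-membered ring at the benzylic carbon. The two new stereocentres, lower C2 and C3, are cis because addition across the (Z)-alkene is suprafacial, and their absolute (2R,3R) sense is to be imposed by the catalyst, which shields one face of the bound quinone methide so that the endo approach of 14 comes from the open face (the upper unit makes the wrong facial isomer a separable diastereomer). The step needs regio- and chemoselectivity: the para-benzyloxy group on the aryl ring of 14 puts the developing positive charge on C2, so the acyloxy-bearing carbon attacks the methide CH2 and oxygen closes on C2, and in 11 the only free phenol is O1 while C6 (upper unit), C8 (bromine), O5 and O7 (benzyl) are blocked, so no other oxygen can close the ring and the quinone methide cannot alkylate its own arene.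

Step 11
Reactants: 16 perbenzylated 8-bromo dimer
Product: 17 (−)-epiafzelechin 3-O-gallate-(4β→6)-(−)-epicatechin 3-O-gallate (CNP0169607.1)
Conditions: H2 (1 atm), Pd(OH)2/C, Et3N (1.1 equiv), THF/MeOH/H2O, rt
Reagents that add atoms: none
Why: Catalytic hydrogenolysis, which removes the thirteen O-benzyl groups and the C8 bromine (Et3N buffering the HBr) while the two aryl esters, the acid-labile interflavan bond and the five stereocentres are left untouched.

**Compound list**

1 | (−)-epiafzelechin, (2R,3R)-2-(4-hydroxyphenyl)chromane-3,5,7-triol | O[C@@H]1Cc2c(O)cc(O)cc2O[C@@H]1c1ccc(O)cc1 | starting material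
2 | 5,7,4′-tri-O-benzyl-(−)-epiafzelechin (2R,3R) | O[C@@H]1Cc2c(OCc3ccccc3)cc(OCc3ccccc3)cc2O[C@@H]1c1ccc(OCc2ccccc2)cc1 | intermediate
3 | 4β-(2-ethoxyethoxy)-5,7,4′-tri-O-benzyl-(−)-epiafzelechin (2R,3R,4S) | O[C@@H]1[C@@H](OCCOCC)c2c(OCc3ccccc3)cc(OCc3ccccc3)cc2O[C@@H]1c1ccc(OCc2ccccc2)cc1 | intermediate
4 | 3,4,5-tris(benzyloxy)benzoic acid | OC(=O)c1cc(OCc2ccccc2)c(OCc2ccccc2)c(OCc2ccccc2)c1 | starting material
5 | 4β-(2-ethoxyethoxy)-5,7,4′-tri-O-benzyl-(−)-epiafzelechin 3-O-[3,4,5-tris(benzyloxy)benzoate] (2R,3R,4S) | O=C(O[C@@H]1[C@@H](OCCOCC)c2c(OCc3ccccc3)cc(OCc3ccccc3)cc2O[C@@H]1c1ccc(OCc2ccccc2)cc1)c1cc(OCc2ccccc2)c(OCc2ccccc2)c(OCc2ccccc2)c1 | intermediate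
6 | 2,4,6-trihydroxybenzaldehyde | O=Cc1c(O)cc(O)cc1O | starting material
7 | 4,6-bis(benzyloxy)-2-hydroxybenzaldehyde | O=Cc1c(O)cc(OCc2ccccc2)cc1OCc1ccccc1 | intermediate
8 | 4,6-bis(benzyloxy)-3-bromo-2-hydroxybenzaldehyde | O=Cc1c(O)c(Br)c(OCc2ccccc2)cc1OCc1ccccc1 | intermediate
9 | 3,5-bis(benzyloxy)-2-bromo-6-(hydroxymethyl)phenol (salicyl alcohol, formed in situ) | OCc1c(O)c(Br)c(OCc2ccccc2)cc1OCc1ccccc1 | intermediate
10 | 3,5-bis(benzyloxy)-2-bromo-6-[(4-methylbenzenesulfonyl)methyl]phenol | Cc1ccc(cc1)S(=O)(=O)Cc1c(O)c(Br)c(OCc2ccccc2)cc1OCc1ccccc1 | intermediate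
11 | 5,7,4′-tri-O-benzyl-4β-{2,6-bis(benzyloxy)-3-bromo-4-hydroxy-5-[(4-methylbenzenesulfonyl)methyl]phenyl}-(−)-epiafzelechin 3-O-[3,4,5-tris(benzyloxy)benzoate] | O=C(O[C@@H]1[C@@H](c2c(OCc3ccccc3)c(Br)c(O)c(CS(=O)(=O)c3ccc(C)cc3)c2OCc2ccccc2)c2c(OCc3ccccc3)cc(OCc3ccccc3)cc2O[C@@H]1c1ccc(OCc2ccccc2)cc1)c1cc(OCc2ccccc2)c(OCc2ccccc2)c(OCc2ccccc2)c1 | intermediate
12 | 3,4-bis(benzyloxy)benzaldehyde | O=Cc1ccc(OCc2ccccc2)c(OCc2ccccc2)c1 | starting material
13 | 1,2-bis(benzyloxy)-4-ethynylbenzene | C#Cc1ccc(OCc2ccccc2)c(OCc2ccccc2)c1 | intermediate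
14 | (Z)-2-[3,4-bis(benzyloxy)phenyl]ethenyl 3,4,5-tris(benzyloxy)benzoate | O=C(O/C=C\c1ccc(OCc2ccccc2)c(OCc2ccccc2)c1)c1cc(OCc2ccccc2)c(OCc2ccccc2)c(OCc2ccccc2)c1 | intermediate
15 | o-quinone methide of 11 (lower A-ring as its 3,5-bis(benzyloxy)-2-bromo-6-methylidenecyclohexa-2,4-dien-1-one form, attached through ring carbon 4 to the 4β position of the upper unit; formed in situ) | O=C(O[C@@H]1[C@@H](C2=C(OCc3ccccc3)C(=C)C(=O)C(Br)=C2OCc2ccccc2)c2c(OCc3ccccc3)cc(OCc3ccccc3)cc2O[C@@H]1c1ccc(OCc2ccccc2)cc1)c1cc(OCc2ccccc2)c(OCc2ccccc2)c(OCc2ccccc2)c1 | intermediate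
16 | 5,7,4′-tri-O-benzyl-(−)-epiafzelechin 3-O-(tri-O-benzylgallate)-(4β→6)-8-bromo-5,7,3′,4′-tetra-O-benzyl-(−)-epicatechin 3-O-(tri-O-benzylgallate) | O=C(O[C@@H]1[C@@H](c2c(OCc4ccccc4)c(Br)c3c(c2OCc2ccccc2)C[C@@H](OC(=O)c2cc(OCc4ccccc4)c(OCc4ccccc4)c(OCc4ccccc4)c2)[C@@H](c2ccc(OCc4ccccc4)c(OCc4ccccc4)c2)O3)c2c(OCc3ccccc3)cc(OCc3ccccc3)cc2O[C@@H]1c1ccc(OCc2ccccc2)cc1)c1cc(OCc2ccccc2)c(OCc2ccccc2)c(OCc2ccccc2)c1 | intermediate
17 | (−)-epiafzelechin 3-O-gallate-(4β→6)-(−)-epicatechin 3-O-gallate (CNP0169607.1) | O=C(O[C@@H]1[C@@H](c2c(O)cc3c(c2O)C[C@@H](OC(=O)c2cc(O)c(O)c(O)c2)[C@@H](c2ccc(O)c(O)c2)O3)c2c(O)cc(O)cc2O[C@@H]1c1ccc(O)cc1)c1cc(O)c(O)c(O)c1 | target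

**Step count and risks**

Total step count: 11. Longest linear sequence: 6 steps (steps 4, 5, 6, 7, 10, 11 from 6; the branch from 1 through steps 1, 2, 3, 7, 10, 11 is equally long).

Step 10 (labelled step, highest risk). Facial discrimination of the dienophile may be insufficient, so that 14 also adds to the other face of 15 and the (2S,3S) lower unit forms. The cis relationship may also be eroded by ionic, stepwise collapse. A slow cycloaddition could let 15 be consumed by water or by acyl transfer from 14 to the phenoxide. The fallback uses only known chemistry and takes the lower unit from the chiral pool. Commercial (−)-epicatechin would be perbenzylated (BnBr, K2CO3, DMF) to 5,7,3′,4′-tetra-O-benzyl-(−)-epicatechin F1. Bromination at C8 (NBS, CH2Cl2, −78 °C) would give 8-bromo-5,7,3′,4′-tetra-O-benzyl-(−)-epicatechin F2. Esterification with acid 4 (DCC, DMAP) would give 8-bromo-5,7,3′,4′-tetra-O-benzyl-(−)-epicatechin 3-O-[3,4,5-tris(benzyloxy)benzoate] F3. TMSOTf-mediated coupling of F3, whose only free A-ring carbon is C6, with electrophile 5 would then give 16 directly. This fallback sets out from 5 and returns to the route at 16.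

Step 7. Self-condensation of ionised 5 through its own A-ring, or ionisation of the benzylic sulfone of 10 by the hard Lewis acid, may outrun attack by the hindered ring carbon of 10. The fallback changes the activation principle to thiophilic activation of a C4 thioether. Alcohol 3 would be converted with benzyl mercaptan and BF3·OEt2 (CH2Cl2, −40 °C) into 4β-(benzylsulfanyl)-5,7,4′-tri-O-benzyl-(−)-epiafzelechin F4. Esterification with 4 (DCC, DMAP) would give 4β-(benzylsulfanyl)-5,7,4′-tri-O-benzyl-(−)-epiafzelechin 3-O-[3,4,5-tris(benzyloxy)benzoate] F5. F5 would be coupled with 10 under AgBF4 (THF/CH2Cl2, 0 °C), a soft activator that cannot ionise the sulfone. This fallback sets out from 3 and returns to the route at 11.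

Step 5. Bromination may fail to discriminate between C3 and C5, or run on to the dibromide. The fallback reverses the order of halogenation and O-alkylation. Triol 6, in which the two ring C–H positions are equivalent, would be monobrominated (NBS, MeCN, −20 °C) to 3-bromo-2,4,6-trihydroxybenzaldehyde F6. Benzylation with two equivalents of BnBr (K2CO3, DMF) should then leave free the hydroxyl that is flanked by both the aldehyde and bromine, for steric reasons. This fallback sets out from 6 and returns to the route at 8.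

**Further compounds**

F1 | step 10 | 5,7,3′,4′-tetra-O-benzyl-(−)-epicatechin (2R,3R) | O[C@@H]1Cc2c(OCc3ccccc3)cc(OCc3ccccc3)cc2O[C@@H]1c1ccc(OCc2ccccc2)c(OCc2ccccc2)c1
F2 | step 10 | 8-bromo-5,7,3′,4′-tetra-O-benzyl-(−)-epicatechin (2R,3R) | O[C@@H]1Cc2c(OCc3ccccc3)cc(OCc3ccccc3)c(Br)c2O[C@@H]1c1ccc(OCc2ccccc2)c(OCc2ccccc2)c1
F3 | step 10 | 8-bromo-5,7,3′,4′-tetra-O-benzyl-(−)-epicatechin 3-O-[3,4,5-tris(benzyloxy)benzoate] (2R,3R) | O=C(O[C@@H]1Cc2c(OCc3ccccc3)cc(OCc3ccccc3)c(Br)c2O[C@@H]1c1ccc(OCc2ccccc2)c(OCc2ccccc2)c1)c1cc(OCc2ccccc2)c(OCc2ccccc2)c(OCc2ccccc2)c1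
F4 | step 7 | 4β-(benzylsulfanyl)-5,7,4′-tri-O-benzyl-(−)-epiafzelechin | O[C@@H]1[C@@H](SCc3ccccc3)c2c(OCc3ccccc3)cc(OCc3ccccc3)cc2O[C@@H]1c1ccc(OCc2ccccc2)cc1
F5 | step 7 | 4β-(benzylsulfanyl)-5,7,4′-tri-O-benzyl-(−)-epiafzelechin 3-O-[3,4,5-tris(benzyloxy)benzoate] | O=C(O[C@@H]1[C@@H](SCc3ccccc3)c2c(OCc3ccccc3)cc(OCc3ccccc3)cc2O[C@@H]1c1ccc(OCc2ccccc2)cc1)c1cc(OCc2ccccc2)c(OCc2ccccc2)c(OCc2ccccc2)c1
F6 | step 5 | 3-bromo-2,4,6-trihydroxybenzaldehyde | O=Cc1c(O)c(Br)c(O)cc1O
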